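**Plan**

- Ring numbering used throughout: C1 = ketone, C2 = C(CH2OH), C3 = CH, C4 = CH–O-isobutyryl, C5 = CH–iPr, C6 = CH–O-acyl. The retrosynthesis cuts the two ester C–O bonds first (the C4 one with inversion), then the ring bond C5–C6, then the chain bonds C1–C2 (acyl–alkenyl) and C3–C4 (alkynyl–aldehyde).
- Enabling feature: C6 bears oxygen and lies between the C1 ketone and the isopropyl-bearing C5. With isopropyl read as reduced isopropenyl, O–C6–C5–C(CH3)=CH2 is the homoallylic-alcohol retron of a carbonyl-ene reaction. Opening C5–C6 gives an acyclic C10 (Z)-alkenylglyoxal, in which C1=O activates and chelates the C6 aldehyde and the ring alkene C2=C3 holds the two ends together.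
- This is the bond that closes when an acyclic monoterpene chain becomes the p-menthane ring in biosynthesis, here with an aldehyde in place of the allyl cation.
- Forward order: C3–C4 (asymmetric alkynylation of prenal), Z-C2=C3 (trans-hydroalumination/iodination), C1–C2 (alkenyllithium plus glycolic Weinreb amide), oxidation/ene closure of the only ring, isopropenyl to isopropyl, ester at C6, ester at C4, desilylation.
- Stereochemistry: only C4 is made by catalysis. In the ene step it relays to C5 (allylic 1,3-strain) and C6 (chelated chair) to give the all-trans ring. C4 is then inverted in the Mitsunobu step that installs the isobutyrate, which gives the 4,5-cis-5,6-trans target. The side-chain E alkene comes from a stabilised Wittig reaction.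
- Helpers: PMB on O4, TBS on both primary alcohols, and the isopropenyl double bond. They are removed in steps 11, 13 and 7.

Key step: step 6

Assumption: the (R,R)-enantiomer of the ProPhenol ligand is taken to give the (S)-carbinol in step 1. If the sense of induction with this enal is the opposite, the (S,S)-ligand is used and nothing else changes.

Step 1
Reactants: 1 3-methylbut-2-enal (prenal); 2 tert-butyldimethyl(prop-2-yn-1-yloxy)silane
Product: 4 (S)-1-[(tert-butyldimethylsilyl)oxy]-6-methylhept-5-en-2-yn-4-ol, via alkynyl(methyl)zinc 3 (not isolated)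
Conditions: Me2Zn (3 equiv), (R,R)-ProPhenol (20 mol %), Ph3P=O (40 mol %), toluene, 0 °C; then aq NH4Cl
Reagents that add atoms: none
Why: Catalytic asymmetric alkynylation of an enal of the zinc–ProPhenol type, in which Me2Zn deprotonates 2 to 3 and the alkynyl group adds 1,2 to the aldehyde inside the chiral dizinc pocket, setting the only catalyst-derived stereocentre (the future C4).

Step 2
Reactants: 4 (S)-1-[(tert-butyldimethylsilyl)oxy]-6-methylhept-5-en-2-yn-4-ol
Product: 6 (S,Z)-1-[(tert-butyldimethylsilyl)oxy]-2-iodo-6-methylhepta-2,5-dien-4-ol, via cyclic alkenylalanate 5 (not isolated)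
Conditions: NaAlH2(OCH2CH2OMe)2 (1.5 equiv), THF, 0 °C to rt; then I2, THF, −78 to 0 °C; aq potassium sodium tartrate
Reagents that add atoms: iodine, II
Why: Hydroxyl-directed trans-hydroalumination of a propargylic alcohol followed by iodinolysis with retention; hydride goes to the carbon next to the carbinol and aluminium to the distal carbon within the five-membered oxaaluminacycle 5, so iodine ends up cis to the carbinol carbon, which is the geometry the ring alkene C2=C3 needs.

Step 3
Reactants: 6 (S,Z)-1-[(tert-butyldimethylsilyl)oxy]-2-iodo-6-methylhepta-2,5-dien-4-ol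
Product: 7 (S,Z)-tert-butyl({2-iodo-4-[(4-methoxybenzyl)oxy]-6-methylhepta-2,5-dien-1-yl}oxy)dimethylsilane
Conditions: NaH, PMBCl, Bu4NI (cat.), THF/DMF, 0 °C to rt
Reagents that add atoms: 4-methoxybenzyl chloride (PMBCl), COc1ccc(CCl)cc1
Why: Williamson etherification; the PMB ether prevents lactol and furan formation from the later (Z)-γ-oxy enone, cannot undergo the 1,4 oxygen-to-carbon shift that a silyl group would suffer in the alkenyllithium of step 5, and can later be removed beside the TBS ethers.

Step 4
Reactants: 8 methyl glycolate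
Product: 9 2-hydroxy-N-methoxy-N-methylacetamide
Conditions: MeNH(OMe)·HCl (1 equiv), iPrMgCl (3 equiv), THF, −20 to 0 °C; then aq NH4Cl
Reagents that add atoms: N,O-dimethylhydroxylamine hydrochloride, CNOC.Cl
Why: Weinreb amide formation from an ester with the magnesium amide of N,O-dimethylhydroxylamine, a procedure that tolerates a free hydroxyl group once it is deprotonated.

Step 5
Reactants: 7 (S,Z)-tert-butyl({2-iodo-4-[(4-methoxybenzyl)oxy]-6-methylhepta-2,5-dien-1-yl}oxy)dimethylsilane; 9 2-hydroxy-N-methoxy-N-methylacetamide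
Product: 12 (S,Z)-3-{[(tert-butyldimethylsilyl)oxy]methyl}-1-hydroxy-5-[(4-methoxybenzyl)oxy]-7-methylocta-3,6-dien-2-one, via alkenyllithium 10 (not isolated), via chloromagnesium alkoxide 11 (not isolated)
Conditions: 7, t-BuLi (2.0 equiv), Et2O, −78 °C; separately 9, iPrMgCl (1.0 equiv), THF, −20 °C; combine, −78 to 0 °C; then aq NH4Cl
Reagents that add atoms: none
Why: Iodine–lithium exchange with retention of alkene geometry followed by the Weinreb ketone synthesis; pre-forming 11 removes the acidic proton and the chelated tetrahedral adduct prevents over-addition, so the ketol should arrive without a protecting group on its hydroxyl.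

Step 6
Reactants: 12 (S,Z)-3-{[(tert-butyldimethylsilyl)oxy]methyl}-1-hydroxy-5-[(4-methoxybenzyl)oxy]-7-methylocta-3,6-dien-2-one
Product: 14 (4R,5R,6R)-2-{[(tert-butyldimethylsilyl)oxy]methyl}-6-hydroxy-4-[(4-methoxybenzyl)oxy]-5-(prop-1-en-2-yl)cyclohex-2-en-1-one (4,5-trans-5,6-trans), via alkenylglyoxal 13 (not isolated)
Conditions: Dess–Martin periodinane (1.1 equiv), CH2Cl2, 0 °C; pentane, filter through Celite under Ar, concentrate cold; crude 13 in CH2Cl2 (0.005 M), ZnBr2 (1.0 equiv), −40 to 0 °C
Reagents that add atoms: none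
Why: The Dess–Martin reagent oxidises the primary ketol of 12 to the (Z)-alkenylglyoxal 13; ZnBr2 then clamps the C1 and C6 carbonyl oxygens s-cis, and C6 bonds to the CH terminus (C5) of the trisubstituted alkene while a hydrogen of an allylic methyl group passes to the aldehyde oxygen in one concerted but asynchronous six-electron process. The closest known reaction types are the type-1 intramolecular carbonyl-ene cyclisation of citronellal to isopulegol with ZnBr2 and the ene reactions of glyoxylates and glyoxals. The six-membered carbocycle closes 6-exo-trig with respect to both π bonds (the isopropylidene carbon and the aldehyde oxygen stay outside the ring), and the Z geometry of C2=C3 set in step 2 keeps C5 and C6 within bonding distance. C5 is controlled by C4: allylic 1,3-strain with the cis methyl group of the isopropylidene unit puts the C4–H bond in the alkene plane and the OPMB group pseudo-equatorial, so the tethered aldehyde can reach only the alkene face that gives the 4,5-trans arrangement. C6 is controlled by the chelate and the chair-like transition state, which place the aldehyde oxygen equatorial and gauche to the equatorial isopropenyl group (5,6-trans), and because C6 is α to the ketone a minor cis isomer should drain to the same diequatorial ketol on mild base treatment. The step needs the aldehyde to react in preference to the ketone (less hindered, more electrophilic, six- rather than five-membered ring) and C–C bond formation to outrun ionisation of the doubly allylic C4–O bond, which the mild chelating Lewis acid, the low temperature, the electron-poor enone flank and high dilution should secure.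

Step 7
Reactants: 14 (4R,5R,6R)-2-{[(tert-butyldimethylsilyl)oxy]methyl}-6-hydroxy-4-[(4-methoxybenzyl)oxy]-5-(prop-1-en-2-yl)cyclohex-2-en-1-one
Product: 15 (4R,5R,6R)-2-{[(tert-butyldimethylsilyl)oxy]methyl}-6-hydroxy-5-isopropyl-4-[(4-methoxybenzyl)oxy]cyclohex-2-en-1-one
Conditions: H2 (1 atm), RhCl(PPh3)3 (5 mol %), toluene/EtOH, rt
Reagents that add atoms: none
Why: Homogeneous hydrogenation with RhCl(PPh3)3 should reduce the 1,1-disubstituted isopropenyl group and leave the trisubstituted conjugated C2=C3 alkene and the benzylic ether untouched, as in the reduction of carvone to carvotanacetone; no stereocentre is affected.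

Step 8
Reactants: 16 2-[(tert-butyldimethylsilyl)oxy]acetaldehyde; 17 ethyl 2-(triphenyl-λ5-phosphanylidene)propanoate
Product: 18 ethyl (E)-4-[(tert-butyldimethylsilyl)oxy]-2-methylbut-2-enoate
Conditions: CH2Cl2, rt
Reagents that add atoms: none
Why: Wittig olefination with a stabilised α-methyl ylide, which should give the (E)-trisubstituted enoate (ester trans to the CH2O group).

Step 9
Reactants: 18 ethyl (E)-4-[(tert-butyldimethylsilyl)oxy]-2-methylbut-2-enoate
Product: 19 (E)-4-[(tert-butyldimethylsilyl)oxy]-2-methylbut-2-enoic acid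
Conditions: LiOH, THF/MeOH/H2O, rt; then 0.5 M HCl to pH 4, 0 °C
Reagents that add atoms: lithium hydroxide, [Li+].[OH-]
Why: Saponification by acyl–oxygen cleavage; the primary TBS ether and the thermodynamically preferred E geometry should survive the mild base and the cold, brief acidification.

Step 10
Reactants: 15 (4R,5R,6R)-2-{[(tert-butyldimethylsilyl)oxy]methyl}-6-hydroxy-5-isopropyl-4-[(4-methoxybenzyl)oxy]cyclohex-2-en-1-one; 19 (E)-4-[(tert-butyldimethylsilyl)oxy]-2-methylbut-2-enoic acid
Product: 21 C6 ester of 15 with 19 [(4R,5S,6R) in enone numbering; the C5 descriptor changes by priority only], via mixed anhydride 20 (not isolated)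
Conditions: 19, 2,4,6-trichlorobenzoyl chloride, Et3N, toluene, rt; then 15, DMAP, toluene, 0 °C to rt
Reagents that add atoms: none
Why: Yamaguchi esterification, suited to a hindered secondary alcohol and an α-branched enoic acid; the C6–O bond is not broken, so the configuration is retained, and C6 already holds its thermodynamically preferred equatorial position.

Step 11
Reactants: 21 C6 ester bearing the C4 OPMB group
Product: 22 (4R,5S,6R)-C4 alcohol: (1R,5R,6S)-3-{[(tert-butyldimethylsilyl)oxy]methyl}-5-hydroxy-6-isopropyl-2-oxocyclohex-3-en-1-yl (E)-4-[(tert-butyldimethylsilyl)oxy]-2-methylbut-2-enoate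
Conditions: DDQ, CH2Cl2/pH 7 buffer (10:1), 0 °C
Reagents that add atoms: none
Why: Oxidative cleavage of a PMB ether with DDQ, which attacks only the electron-rich benzylic position and should spare the silyl ethers, the ester and the electron-poor enone.

Step 12
Reactants: 22 (4R,5S,6R)-C4 alcohol; 23 isobutyric acid
Product: 25 (4S,5S,6R)-bis-TBS diester: (1R,5S,6S)-3-{[(tert-butyldimethylsilyl)oxy]methyl}-5-(isobutyryloxy)-6-isopropyl-2-oxocyclohex-3-en-1-yl (E)-4-[(tert-butyldimethylsilyl)oxy]-2-methylbut-2-enoate, via alkoxyphosphonium isobutyrate 24 (not isolated)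
Conditions: PPh3, DIAD, toluene, 0 °C to rt
Reagents that add atoms: none
Why: Mitsunobu esterification, in which isobutyrate displaces the pseudo-equatorial allylic oxyphosphonium group of 24 from the axial direction in an SN2 process that inverts C4 to S (4,5-cis); the equatorial leaving group has no antiperiplanar hydrogen and the enone disfavours ionisation, so elimination and racemising pathways should stay minor.

Step 13
Reactants: 25 (4S,5S,6R)-bis-TBS diester
Product: 26 target, (1R,5S,6S)-3-(hydroxymethyl)-5-(isobutyryloxy)-6-isopropyl-2-oxocyclohex-3-en-1-yl (E)-4-hydroxy-2-methylbut-2-enoate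
Conditions: HF·pyridine, pyridine, THF, 0 °C to rt
Reagents that add atoms: none
Why: Fluoride-mediated cleavage of the two primary TBS ethers under buffered, weakly acidic conditions; these should cause no acyl migration, no epimerisation at C6 and no lactonisation of the E-configured hydroxy enoate.

**Compound list**

1 | 3-methylbut-2-enal (prenal) | CC(C)=CC=O | starting material
2 | tert-butyldimethyl(prop-2-yn-1-yloxy)silane | C#CCO[Si](C)(C)C(C)(C)C | starting material
3 | methyl{3-[(tert-butyldimethylsilyl)oxy]prop-1-yn-1-yl}zinc (formed in the flask) | C[Zn]C#CCO[Si](C)(C)C(C)(C)C | intermediate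
4 | (S)-1-[(tert-butyldimethylsilyl)oxy]-6-methylhept-5-en-2-yn-4-ol | CC(C)=C[C@H](O)C#CCO[Si](C)(C)C(C)(C)C | intermediate
5 | sodium alkenylalanate, five-membered 1,2-oxaaluminacycle with two 2-methoxyethoxy groups on aluminium (formed in the flask) | COCCO[Al-]1(OCCOC)O[C@@H](C=C(C)C)C=C1CO[Si](C)(C)C(C)(C)C.[Na+] | intermediate
6 | (S,Z)-1-[(tert-butyldimethylsilyl)oxy]-2-iodo-6-methylhepta-2,5-dien-4-ol | CC(C)=C[C@H](O)/C=C(\I)CO[Si](C)(C)C(C)(C)C | intermediate
7 | (S,Z)-tert-butyl({2-iodo-4-[(4-methoxybenzyl)oxy]-6-methylhepta-2,5-dien-1-yl}oxy)dimethylsilane | CC(C)=C[C@H](OCc1ccc(OC)cc1)/C=C(\I)CO[Si](C)(C)C(C)(C)C | intermediate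
8 | methyl glycolate | COC(=O)CO | starting material
9 | 2-hydroxy-N-methoxy-N-methylacetamide | CON(C)C(=O)CO | intermediate
10 | alkenyllithium from 7, lithium in place of iodine, geometry and carbinol configuration as in 7 (formed in the flask) | CC(C)=C[C@H](OCc1ccc(OC)cc1)/C=C(\[Li])CO[Si](C)(C)C(C)(C)C | intermediate
11 | chloromagnesium alkoxide of 9 (formed in the flask) | CON(C)C(=O)CO[Mg]Cl | intermediate
12 | (S,Z)-3-{[(tert-butyldimethylsilyl)oxy]methyl}-1-hydroxy-5-[(4-methoxybenzyl)oxy]-7-methylocta-3,6-dien-2-one | CC(C)=C[C@H](OCc1ccc(OC)cc1)/C=C(/CO[Si](C)(C)C(C)(C)C)C(=O)CO | intermediate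
13 | (S,Z)-3-{[(tert-butyldimethylsilyl)oxy]methyl}-5-[(4-methoxybenzyl)oxy]-7-methyl-2-oxoocta-3,6-dienal (formed in the flask) | CC(C)=C[C@H](OCc1ccc(OC)cc1)/C=C(/CO[Si](C)(C)C(C)(C)C)C(=O)C=O | intermediate
14 | (4R,5R,6R)-2-{[(tert-butyldimethylsilyl)oxy]methyl}-6-hydroxy-4-[(4-methoxybenzyl)oxy]-5-(prop-1-en-2-yl)cyclohex-2-en-1-one | O[C@H]1C(=O)C(CO[Si](C)(C)C(C)(C)C)=C[C@@H](OCc2ccc(OC)cc2)[C@@H]1C(C)=C | intermediate
15 | (4R,5R,6R)-2-{[(tert-butyldimethylsilyl)oxy]methyl}-6-hydroxy-5-isopropyl-4-[(4-methoxybenzyl)oxy]cyclohex-2-en-1-one | O[C@H]1C(=O)C(CO[Si](C)(C)C(C)(C)C)=C[C@@H](OCc2ccc(OC)cc2)[C@@H]1C(C)C | intermediate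
16 | 2-[(tert-butyldimethylsilyl)oxy]acetaldehyde | O=CCO[Si](C)(C)C(C)(C)C | starting material
17 | ethyl 2-(triphenyl-λ5-phosphanylidene)propanoate | CCOC(=O)C(C)=P(c1ccccc1)(c1ccccc1)c1ccccc1 | starting material
18 | ethyl (E)-4-[(tert-butyldimethylsilyl)oxy]-2-methylbut-2-enoate | CCOC(=O)/C(C)=C/CO[Si](C)(C)C(C)(C)C | intermediate
19 | (E)-4-[(tert-butyldimethylsilyl)oxy]-2-methylbut-2-enoic acid | OC(=O)/C(C)=C/CO[Si](C)(C)C(C)(C)C | intermediate
20 | mixed anhydride of 19 and 2,4,6-trichlorobenzoic acid (formed in the flask) | C/C(=C\CO[Si](C)(C)C(C)(C)C)C(=O)OC(=O)c1c(Cl)cc(Cl)cc1Cl | intermediate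
21 | (1R,5R,6S)-3-{[(tert-butyldimethylsilyl)oxy]methyl}-6-isopropyl-5-[(4-methoxybenzyl)oxy]-2-oxocyclohex-3-en-1-yl (E)-4-[(tert-butyldimethylsilyl)oxy]-2-methylbut-2-enoate | C/C(=C\CO[Si](C)(C)C(C)(C)C)C(=O)O[C@H]1C(=O)C(CO[Si](C)(C)C(C)(C)C)=C[C@@H](OCc2ccc(OC)cc2)[C@@H]1C(C)C | intermediate
22 | (1R,5R,6S)-3-{[(tert-butyldimethylsilyl)oxy]methyl}-5-hydroxy-6-isopropyl-2-oxocyclohex-3-en-1-yl (E)-4-[(tert-butyldimethylsilyl)oxy]-2-methylbut-2-enoate | C/C(=C\CO[Si](C)(C)C(C)(C)C)C(=O)O[C@H]1C(=O)C(CO[Si](C)(C)C(C)(C)C)=C[C@@H](O)[C@@H]1C(C)C | intermediate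
23 | isobutyric acid | CC(C)C(=O)O | starting material
24 | C4 alkoxytriphenylphosphonium isobutyrate derived from 22 (formed in the flask) | C/C(=C\CO[Si](C)(C)C(C)(C)C)C(=O)O[C@H]1C(=O)C(CO[Si](C)(C)C(C)(C)C)=C[C@@H](O[P+](c2ccccc2)(c2ccccc2)c2ccccc2)[C@@H]1C(C)C.CC(C)C(=O)[O-] | intermediate
25 | (1R,5S,6S)-3-{[(tert-butyldimethylsilyl)oxy]methyl}-5-(isobutyryloxy)-6-isopropyl-2-oxocyclohex-3-en-1-yl (E)-4-[(tert-butyldimethylsilyl)oxy]-2-methylbut-2-enoate | C/C(=C\CO[Si](C)(C)C(C)(C)C)C(=O)O[C@H]1C(=O)C(CO[Si](C)(C)C(C)(C)C)=C[C@H](OC(=O)C(C)C)[C@@H]1C(C)C | intermediate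
26 | (1R,5S,6S)-3-(hydroxymethyl)-5-(isobutyryloxy)-6-isopropyl-2-oxocyclohex-3-en-1-yl (E)-4-hydroxy-2-methylbut-2-enoate | C/C(=C\CO)C(=O)O[C@H]1C(=O)C(CO)=C[C@H](OC(=O)C(C)C)[C@@H]1C(C)C | target

Total step count: 13. Longest linear sequence: 10 steps (steps 1, 2, 3, 5, 6, 7, 10, 11, 12, 13).

**Steps most likely to fail**

Step 6. The alkenylglyoxal may hydrate or oligomerise. Its doubly activated C2=C3 bond may isomerise from Z to E, which takes the two ends out of reach. ZnBr2 may also ionise the doubly allylic C4–O bond before the C–C bond forms.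
The fallback sets out from 12 and comes back at 14. It takes the enophile one oxidation level lower, so that the alkene is no longer conjugated.
- Luche reduction of 12 (NaBH4, CeCl3·7H2O, MeOH, −78 °C) should give the carbinol-epimeric allylic 1,2-diol F1.
- Selective nitroxyl oxidation of its primary alcohol (TEMPO, N-chlorosuccinimide, Bu4NCl, CH2Cl2/aqueous buffer pH 8.6) should give the α-hydroxy aldehyde F2.
- Me2AlCl (2.2 equiv, CH2Cl2, −78 °C) first forms the aluminium alkoxide, chelates the aldehyde and should promote the same type-1 ene closure to the cyclohex-2-ene-1,6-diol F3.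
- Both carbinol epimers converge, because MnO2 (CH2Cl2, rt) then oxidises only the allylic C1 carbinol to the enone 14.

Step 12. Displacement at C4 beside the isopropyl group may be slow with a weakly acidic carboxylic acid. Acyl transfer with retention could then take over, or loss of the activated oxygen toward a cross-conjugated dienone and its phenol tautomer.
The fallback sets out from 22 and comes back at 25. It separates inversion from acylation.
- A Mitsunobu reaction with the much more acidic chloroacetic acid (PPh3, DIAD, toluene, 0 °C) should give the inverted C4 chloroacetate F4.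
- Thiourea (NaHCO3, EtOH/THF, rt) removes only the chloroacetyl group and should give the 4,5-cis alcohol F5.
- Isobutyric anhydride (DMAP, pyridine, CH2Cl2, 0 °C) then acylates with retention to give 25.

Step 5. Addition to the anionic, poorly soluble alkoxide 11 may be slow. On warming, the alkenyllithium would then be lost by proton transfer or by β-elimination of silyloxide to an allene.
The fallback sets out from 7 and comes back at 12.
- The alkenyllithium 10 is trapped at −78 °C by neutral, commercially available 2-chloro-N-methoxy-N-methylacetamide to give the α-chloro enone F6.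
- HCO2Na (DMF, rt) displaces the chloride to give the α-formyloxy enone F7.
- Mild methanolysis (NaHCO3, MeOH, 0 °C) releases the ketol 12.

Further compounds
F1 | step 6 | (5S,3Z)-3-{[(tert-butyldimethylsilyl)oxy]methyl}-5-[(4-methoxybenzyl)oxy]-7-methylocta-3,6-diene-1,2-diol, both C2 epimers | CC(C)=C[C@H](OCc1ccc(OC)cc1)/C=C(/CO[Si](C)(C)C(C)(C)C)C(O)CO
F2 | step 6 | (5S,3Z)-3-{[(tert-butyldimethylsilyl)oxy]methyl}-2-hydroxy-5-[(4-methoxybenzyl)oxy]-7-methylocta-3,6-dienal, both C2 epimers | CC(C)=C[C@H](OCc1ccc(OC)cc1)/C=C(/CO[Si](C)(C)C(C)(C)C)C(O)C=O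
F3 | step 6 | (4R,5R,6R)-2-{[(tert-butyldimethylsilyl)oxy]methyl}-4-[(4-methoxybenzyl)oxy]-5-(prop-1-en-2-yl)cyclohex-2-ene-1,6-diol, ring numbering as in 14, both C1 epimers | O[C@H]1C(O)C(CO[Si](C)(C)C(C)(C)C)=C[C@@H](OCc2ccc(OC)cc2)[C@@H]1C(C)=C
F4 | step 12 | (1R,5S,6S)-3-{[(tert-butyldimethylsilyl)oxy]methyl}-5-(2-chloroacetoxy)-6-isopropyl-2-oxocyclohex-3-en-1-yl (E)-4-[(tert-butyldimethylsilyl)oxy]-2-methylbut-2-enoate | C/C(=C\CO[Si](C)(C)C(C)(C)C)C(=O)O[C@H]1C(=O)C(CO[Si](C)(C)C(C)(C)C)=C[C@H](OC(=O)CCl)[C@@H]1C(C)C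
F5 | step 12 | (1R,5S,6S)-3-{[(tert-butyldimethylsilyl)oxy]methyl}-5-hydroxy-6-isopropyl-2-oxocyclohex-3-en-1-yl (E)-4-[(tert-butyldimethylsilyl)oxy]-2-methylbut-2-enoate | C/C(=C\CO[Si](C)(C)C(C)(C)C)C(=O)O[C@H]1C(=O)C(CO[Si](C)(C)C(C)(C)C)=C[C@H](O)[C@@H]1C(C)C
F6 | step 5 | (S,Z)-3-{[(tert-butyldimethylsilyl)oxy]methyl}-1-chloro-5-[(4-methoxybenzyl)oxy]-7-methylocta-3,6-dien-2-one | CC(C)=C[C@H](OCc1ccc(OC)cc1)/C=C(/CO[Si](C)(C)C(C)(C)C)C(=O)CCl
F7 | step 5 | (S,Z)-3-{[(tert-butyldimethylsilyl)oxy]methyl}-5-[(4-methoxybenzyl)oxy]-7-methyl-2-oxoocta-3,6-dien-1-yl formate | CC(C)=C[C@H](OCc1ccc(OC)cc1)/C=C(/CO[Si](C)(C)C(C)(C)C)C(=O)COC=O
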